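**Built-in leftover.** Each X takes up one J and one L, and L is charged below J, so 0.485 M of J stays over and X is capped at 50.0 % of the J charged.

    J + E ⇌ J.E (K1 = 0.56 /M, k1 = 3.16 /M/h, Ea1 = 69.0 kJ/mol, ΔH1 = −36.0 kJ/mol)
    L + J.E → L.J.E (k2 = 5.81 /M/h, Ea2 = 63.0 kJ/mol)
    L.J.E → G (k3 = 34.6 /h, Ea3 = 86.0 kJ/mol)
    G → E + X (k4 = 8.74 /h, Ea4 = 81.0 kJ/mol)
    (constants at 20 °C)

the same everywhere: J 0.97 M; L 0.485 M; E 48 mM; time 6.0 d
- south: temperature 60 °C
- north-east: temperature 40 °C
- south-east: temperature 80 °C
- north: temperature 20 °C

- all constants are for 20 °C and move with temperature by the activation energies and enthalpies

* the best flask by amount of X, in percent of the J charged; "all alike" if 1.5 percentage points covers them all (south / north-east / south-east / north / all alike)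
* amount of X at the end, in percent of the J charged, south
* amount of X at the end, in percent of the J charged, north-east
* amount of X at the end, in percent of the J charged, south-east
* amount of X at the end, in percent of the J charged, north

**Bench rule.** With J in excess, the habit is to call the catalyst saturated and the rate zero order, set by the slower first-order constant times the catalyst charge. G → E + X is slower than L.J.E → G, so at 20 °C the rule gets through the L charge in 1.16 h.

**Its border.** Saturation needs K[J] well above one, with K the binding constant of J to E. In north, K[J] is 0.543 at the charge and falls to 0.272 at the leftover J, so the rule fails there. J.E then holds a share of 0.214 of the catalyst, and free E is the resting state. With k the constant of L + J.E, k[L] starts at 2.82 /h, below 8.74 /h, and it falls as L is used, so in the tail of north this addition is the rate-limiting step and L is the concentration that sets the order.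

**Tail time.** The rate in north is then k[L][J.E], pseudo-first-order in L. The tail time τ is the inverse of k[J.E], here 16.8 h: the time in which L falls by a factor e while J stands in excess. The 6.0 d span 8.57 τ, so this reckoning puts the L left in north at 0.0189 % of its charge. The activation energy of the addition exceeds the size of the binding enthalpy, so the product kK climbs with temperature and τ shortens in the warmer flasks. This reckoning therefore puts each flask at the cap of 50.0 %, since the time exceeds τ.

**Forecast, result.** The forecast gives all alike, with 50 % south, 50 % north-east, 50 % south-east and 50 % north, because “L is the limiting reagent at half the J charge”. The flasks give all alike: 50.0 % south, 50.0 % north-east, 50.0 % south-east, 50.0 % north.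

**Why north stops.** With L held at its charge, X in north reaches 99.9 % instead of 50.0 %, so the falling level of L is the main reason for the stop. L in north reads 1.22 % at 3.00 d and 0.0179 % at 6.00 d, a reading of 17.1 h per factor e, against the reckoned τ of 16.8 h.

**Less catalyst.** A neighbour flask is north with 0.012 M of E, and with the share of J.E held, τ scales inversely with the catalyst charge, giving 67.2 h. For this neighbour flask the reckoning puts the L left at 11.7 % of its charge and X at 44.1 %. The computed neighbour flask ends with L at 10.1 % and X at 44.9 %.

(Its constants are assumed.)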